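## Analysis of the target

The target (37) is a germacranolide: a ten-membered carbocycle C1–C10 that is trans-fused at C6–C7 to an α-methylene-γ-butyrolactone (O on C6, C12 carbonyl, C11=C13). It carries a 1,10-epoxide, a Z-configured trisubstituted C4=C5 alkene whose C4 substituent C15 is a hydroxymethyl group, a free allylic hydroxyl at C3 and an (S)-2-methylbutanoate at C8. The ring holds six stereocentres, C1 (R), C3 (S), C6 (R), C7 (R), C8 (R) and C10 (R), and the ester side chain a seventh (S). H6 and H7 are trans, the C8–O and C10–O bonds are 1,3-anti across the C9 methylene, and the epoxide is trans (C2 and C9 on opposite faces). C3 is insulated from the other centres by C2 and the alkene and has to be set on its own. The sensitive groups are the α-methylene lactone (a Michael acceptor that tolerates neither nucleophilic base nor reductants), the epoxide lying across the ring from an alkene (acid-induced transannular opening), the C8 ester next to the lactone (acyl transfer to an 8,12-olide) and the Z geometry of C4=C5. The synthesis is hard because a medium ring has to be closed against entropy and transannular strain, and because stereocentres set on the flexible ring would depend on its conformation. The strategy rests on one feature: the oxygens on C8 and C10 are 1,3-related through C9, and C10 is a fully substituted, methyl-bearing C–O centre. This is the pattern left by the addition of a C8 ketone enolate (nucleophilic at C9) to a C10 methyl ketone, and the C10 oxygen so formed is the nucleophile that can later close the epoxide at C1.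

## Retrosynthetic reasoning

37 is traced back to its bis-silyl ether 36 by cutting the two O–Si bonds at C3 and C15. These hydroxyls are kept masked to the end because, free, they would compete in the sulfonylation and acylation steps; the forward step has to remove both groups without touching epoxide, methylene lactone or ester.

The epoxide C1–O bond of 36 is cut so that the oxygen stays on C10: this leads to mesylate 35, to the 1,10-diol 34 and to its C1 triethylsilyl ether 33, all with the opposite configuration at C1. Direct epoxidation of a C1=C10 alkene would leave the facial selectivity to the ring conformation; the displacement instead transfers the configuration of two centres that are set under control. The forward steps need selective unmasking of C1–O, sulfonylation of the secondary hydroxyl only, and closure with inversion.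

The acyl C–O bond at C8 of 33 is cut to diol 31 and acid 32, which brings its stereocentre from the chiral pool. The ester is attached after C13 is in place so that its α-C–H never meets a strong base.

The C11=C13 bond of 31 is cut back to the lactone methylene of 28 (through Mannich base 29 and ammonium salt 30). The exocyclic alkene is reducible and electrophilic and cannot be carried through the ring closure; once C8 is a carbinol, C11 is the only enolisable position left.

The C8 carbinol of 28 comes from ketone 27. The 1,3-anti relation between C8–O and C10–O is what intramolecular hydride delivery from the C10 hydroxyl provides, so the stereocentre made in the ring closure controls the next one.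

The C9–C10 bond of 27 is cut to the seco bromomethyl ketone 25 (through enolate 26). This is the one ring bond whose cleavage is a carbonyl-addition retron with both oxygens (C8, C10) already where the target has them. It creates a single stereocentre (C10), since C9 is a methylene, and it leaves C1, C3, C6 and C7 to be set in acyclic or five-ring intermediates. The bromine fixes the site of enolate formation at C9, away from C7, where an enolate would expel the lactone carboxylate. The forward reaction has to close a ten-membered ring and choose the C10 face anti to the C1 silyloxy group.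

The C8–C9 bond of 25 is cut to acid 22 by way of diazoketone 24 and mixed anhydride 23, a one-carbon homologation that needs no enolate chemistry next to the lactone.

The lactone triad of 22 (C6–O, C7–C8, C11–C12) is a paraconic acid. It is cut at C6–C7 and at the lactone C–O bond to enal 15 and the succinate imide 18 (via enolate 19, aldol 20 and lactone imide 21); an auxiliary-controlled syn-aldol sets C6 and C7 together, and lactonisation gives the trans ring. Imide 18 is cut at the N–acyl bond to oxazolidinone 16 and acid chloride 17.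

Enal 15 is traced to allylic alcohol 14 and this to Weinreb amide 13 by cutting C10–C14. The methyl ketone is unmasked before any lactone or second ketone exists, and the same operation frees the C6 oxygen.

The C3 carbinol of 13 (via alcohol 12) is taken back to enone 11 and to the epimeric alcohols 10. The 1,3-induction from C1 in the C–C bond-forming step is not dependable, so C3 is set afterwards by a catalyst-controlled reduction.

The C3–C4 bond of 10 is cut to aldehyde 4 and alkenyl iodide 9; the Z geometry of C4=C5 and the C15 oxygen come in ready-made with 9.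

Iodide 9 goes back through alcohol 8 and alanate 7 to the monosilyl ether 6 of diol 5. A hydroxyl-directed trans-hydrometalation places iodine and geometry in one step. C15 carries a tert-butyldiphenylsilyl group so that the C1 triethylsilyl ether can later be removed with a wide margin.

Aldehyde 4 goes back through hydroxy amide 3 and silyl ether 2 to lactone 1, which supplies C10, C1, C2 and C3 with the C1 stereocentre and with its two termini already differentiated as acyl and alkoxy carbon.

## Alternatives that were turned down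

Alternative 1: The cut is the lactone C6–O bond alone. The precursor is the ring acid A2, a 2-(cyclodecenyl)acrylic acid in which epoxide, C8 ester, both silyl ethers and C13 are present and C6 is an allylic methylene. In the forward sense the carboxyl radical of A2 takes the hydrogen from C6 through a six-membered transition state, the allyl radical is oxidised, and the carboxylate closes on C6 to give A1, the bis-silyl ether of 37. In its favour, the lactone appears in the last skeletal step and neither a late methylenation nor the C1 protecting-group sequence is needed. Its endgame is one desilylation, and on this point it is clearly stronger than the chosen route, which needs eight steps after ring closure. Against it, the carboxyl radical of an acrylic acid can add to its own alkene or decarboxylate before it abstracts hydrogen, and C8–H, activated by the ester oxygen, is reached through the same size of transition state. The C4–C5–C6 allyl intermediate can lose the Z geometry or be captured at C4, the configuration at C6 is left to the ring conformation, and the epoxide must survive oxidising, cation-forming conditions next to a transannular alkene. Above all, A2 already contains the ten-membered ring and five ring stereocentres, so the hard part is moved and not solved. The chosen route offers in its place a C6/C7 pair fixed by an auxiliary-controlled aldol and a ring closure of a known reaction type.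

Alternative 2: The cuts are C1–C2 and O–C3. The precursor is oxime A4, with the lactone, the quaternary C10 and a terminal diene in place. In the forward sense A4 is oxidised to the nitrile oxide, which adds across the vinyl group C2=C3 and gives A3, the ten-membered carbocycle bridged by an isoxazoline. In its favour, one step forms the ring, a C–C bond and the C3–O bond. The dipole is made under near-neutral conditions and tolerates lactone and silyl ethers, with no enolate beside the lactone and no reducible group at risk; in functional-group tolerance of the ring-closing step it is at least as strong as the samarium aldol. Against it, the required regiochemistry places the C=N bond at a bridgehead of a ten-membered ring, a mode that is usual only for larger rings, and dimerisation of the dipole competes. C3 is created in the cycloaddition, so its configuration depends on macrocyclic facial selectivity. Afterwards the N–O bond must be cleaved beside alkene and lactone, the C1 ketone reduced selectively next to the quaternary C10, C1–O and C3–O told apart, C10–O freed and the C8 ether exchanged for the ester. That is a longer endgame with two centres (C1, C3) under substrate control, whereas the chosen route leaves only C10 to the ring closure.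

Alternative 3: The C8–C9 bond is formed while the C1–C6 bond of a six-membered ring is broken. The precursor is A6, a 1-alkenyl-2-isopropenylcyclohexenol. In the forward sense the potassium alkoxide of A6 rearranges through a chair ([3,3], anionic oxy-Cope) and the six-membered ring opens into the ten-membered dienone A5. In its favour, the ring expansion is concerted, needs no high dilution and gives the E geometry of C1=C10 from the chair; on the ring-forming step itself it is stronger than the samarium aldol, and A6 would come from a cheap terpene. Against it, A5 holds only two of the stereocentres (C3, C8), no C15 oxygen, no C11–C12 unit, and C6 as a ketone. Controlled alkylation at C7, reduction of C6, lactonisation, allylic oxidation of the Z-methyl group, face-selective epoxidation of C1=C10 beside C4=C5, ether-to-ester exchange and methylenation would all have to be done on the flexible ring. That puts at least four centres (C1, C10, C6, C7) under substrate control and needs more steps after ring formation than the chosen route. The chosen route pays with a riskier ring closure, but every centre except C10 and C8 is set by reagent or chiral-pool control before the ring exists, and the epoxide is made by displacement.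

Key step: step 18

## Route

Assumption: lactone 1, the reduction–lactonisation product of (S)-malic acid, and acid chloride 17 are bought. Atom labels C1–C15 are the germacrane positions of 37 and are used for all intermediates.

Abbreviations: TES = triethylsilyl, TBS = tert-butyldimethylsilyl, TBDPS = tert-butyldiphenylsilyl. R* = (1Z,3S,5S)-3-(tert-butyldimethylsilyloxy)-2-[(tert-butyldiphenylsilyloxy)methyl]-6-oxo-5-(triethylsilyloxy)hept-1-en-1-yl, that is C5=C4(C15)–C3–C2–C1–C10(=O)–C14.

Step 1
Reactants: 1 (S)-3-hydroxyoxolan-2-one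
Product: 2 (S)-3-(triethylsilyloxy)oxolan-2-one
Conditions: TESCl, imidazole, DMF, 0 °C → rt
Reagents that add atoms: chlorotriethylsilane, CC[Si](Cl)(CC)CC
Why: Standard O-silylation of a secondary alcohol that leaves the stereocentre (future C1) untouched; the triethylsilyl ether is a poor chelator and can later be removed beside tert-butyl-substituted silyl ethers.

Step 2
Reactants: 2 (S)-3-(triethylsilyloxy)oxolan-2-one
Product: 3 (S)-4-hydroxy-N-methoxy-N-methyl-2-(triethylsilyloxy)butanamide
Conditions: MeNH(OMe)·HCl, AlMe3, CH2Cl2, 0 °C → rt; aqueous potassium sodium tartrate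
Reagents that add atoms: N,O-dimethylhydroxylamine hydrochloride, CNOC.Cl
Why: Weinreb aminolysis of a γ-lactone by the aluminium amide opens the ring at the acyl C–O bond, so that C10 becomes a masked methyl ketone and C3 a primary alcohol; the α-stereocentre is not enolised, and the crude product is used at once so that it cannot relactonise.

Step 3
Reactants: 3 (S)-4-hydroxy-N-methoxy-N-methyl-2-(triethylsilyloxy)butanamide
Product: 4 (S)-N-methoxy-N-methyl-4-oxo-2-(triethylsilyloxy)butanamide
Conditions: Dess–Martin periodinane, NaHCO3, CH2Cl2, 0 °C → rt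
Reagents that add atoms: none
Why: Buffered hypervalent-iodine oxidation of the primary alcohol to the aldehyde under non-basic conditions, which avoids β-elimination of the silyloxy group; the aldehyde is used crude.

Step 4
Reactants: 5 but-2-yne-1,4-diol
Product: 6 4-(tert-butyldiphenylsilyloxy)but-2-yn-1-ol
Conditions: NaH (1 equiv), THF, 0 °C; TBDPSCl (1 equiv); diol in excess
Reagents that add atoms: tert-butyl(chloro)diphenylsilane, CC(C)(C)[Si](Cl)(c1ccccc1)c1ccccc1
Why: Monosilylation of a symmetrical diol through its sparingly soluble monosodium alkoxide; the silyl group is the future C15 protecting group and is robust toward acid.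

Step 5
Reactants: 6 4-(tert-butyldiphenylsilyloxy)but-2-yn-1-ol
Product: 8 (Z)-4-(tert-butyldiphenylsilyloxy)-3-iodobut-2-en-1-ol, via sodium alkenylalanate 7 (not isolated)
Conditions: NaAlH2(OCH2CH2OMe)2, THF, 0 °C; then I2, −78 → 0 °C
Reagents that add atoms: iodine, II
Why: Hydroxyl-directed trans-hydroalumination delivers hydride to the alkyne carbon next to the carbinol and places aluminium on the distal carbon in the five-membered alanate 7. Iodinolysis with retention then gives the Z-alkenyl iodide (I cis to CH2OH), the geometry that puts C3 and C6 cis on C4=C5.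

Step 6
Reactants: 8 (Z)-4-(tert-butyldiphenylsilyloxy)-3-iodobut-2-en-1-ol
Product: 9 (Z)-4-(tert-butyldiphenylsilyloxy)-3-iodobut-2-en-1-yl acetate
Conditions: Ac2O, pyridine, 4-(dimethylamino)pyridine (cat.), CH2Cl2, 0 °C
Reagents that add atoms: acetic anhydride, CC(=O)OC(C)=O
Why: Simple acetylation; the acetate is inert to organochromium reagents and is removed later by the Grignard reagent of step 11, so no separate deprotection is needed.

Step 7
Reactants: 4 (S)-N-methoxy-N-methyl-4-oxo-2-(triethylsilyloxy)butanamide; 9 (Z)-4-(tert-butyldiphenylsilyloxy)-3-iodobut-2-en-1-yl acetate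
Product: 10 (2S,4RS,5Z)-7-acetoxy-5-[(tert-butyldiphenylsilyloxy)methyl]-4-hydroxy-N-methoxy-N-methyl-2-(triethylsilyloxy)hept-5-enamide
Conditions: CrCl2 (4 equiv), NiCl2 (2 mol %), DMSO, rt
Reagents that add atoms: none
Why: Nozaki–Hiyama–Kishi coupling: zerovalent nickel inserts into the C–I bond with retention and the alkenylchromium species adds only to the aldehyde, so Weinreb amide, acetate and silyl ethers are tolerated and C3–C4 is formed with the Z alkene intact. The configuration at C3 is not controlled here because it is reset in steps 8 and 9.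

Step 8
Reactants: 10 (2S,4RS,5Z)-7-acetoxy-5-[(tert-butyldiphenylsilyloxy)methyl]-4-hydroxy-N-methoxy-N-methyl-2-(triethylsilyloxy)hept-5-enamide
Product: 11 (2S,5Z)-7-acetoxy-5-[(tert-butyldiphenylsilyloxy)methyl]-N-methoxy-N-methyl-4-oxo-2-(triethylsilyloxy)hept-5-enamide
Conditions: Dess–Martin periodinane, NaHCO3, CH2Cl2, 0 °C → rt
Reagents that add atoms: none
Why: Oxidation of the allylic alcohol converges both C3 epimers on one enone; the neutral conditions keep the Z geometry and also remove the hydroxyl that could lactonise onto the amide.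

Step 9
Reactants: 11 (2S,5Z)-7-acetoxy-5-[(tert-butyldiphenylsilyloxy)methyl]-N-methoxy-N-methyl-4-oxo-2-(triethylsilyloxy)hept-5-enamide
Product: 12 (2S,4S,5Z)-7-acetoxy-5-[(tert-butyldiphenylsilyloxy)methyl]-4-hydroxy-N-methoxy-N-methyl-2-(triethylsilyloxy)hept-5-enamide
Conditions: (R)-1-methyl-3,3-diphenyltetrahydro-1H,3H-pyrrolo[1,2-c][1,3,2]oxazaborole [(R)-Me-CBS] (0.5 equiv), catecholborane, toluene, −78 °C
Reagents that add atoms: none
Why: Corey–Bakshi–Shibata reduction in which the α-branched alkenyl group is the large substituent and the C2 methylene the small one, so the (R)-catalyst should deliver hydride to give the (S)-carbinol at C3. Only 1,2-reduction is expected, and amide and acetate are not reduced at −78 °C.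

Step 10
Reactants: 12 (2S,4S,5Z)-7-acetoxy-5-[(tert-butyldiphenylsilyloxy)methyl]-4-hydroxy-N-methoxy-N-methyl-2-(triethylsilyloxy)hept-5-enamide
Product: 13 (2S,4S,5Z)-7-acetoxy-4-(tert-butyldimethylsilyloxy)-5-[(tert-butyldiphenylsilyloxy)methyl]-N-methoxy-N-methyl-2-(triethylsilyloxy)hept-5-enamide
Conditions: TBSOTf, 2,6-lutidine, CH2Cl2, −78 °C
Reagents that add atoms: tert-butyldimethylsilyl trifluoromethanesulfonate, CC(C)(C)[Si](C)(C)OS(=O)(=O)C(F)(F)F
Why: Silylation of the hindered allylic alcohol with the silyl triflate, done cold and at once so that the γ-hydroxy amide cannot lactonise. C3–O must be capped before C6 is oxidised, because a free C3 hydroxyl cis to C6 would close to a lactol.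

Step 11
Reactants: 13 (2S,4S,5Z)-7-acetoxy-4-(tert-butyldimethylsilyloxy)-5-[(tert-butyldiphenylsilyloxy)methyl]-N-methoxy-N-methyl-2-(triethylsilyloxy)hept-5-enamide
Product: 14 (3S,5S,6Z)-5-(tert-butyldimethylsilyloxy)-6-[(tert-butyldiphenylsilyloxy)methyl]-8-hydroxy-3-(triethylsilyloxy)oct-6-en-2-one
Conditions: MeMgBr (5 equiv), THF, −20 → 0 °C; aq. NH4Cl
Reagents that add atoms: methylmagnesium bromide, C[Mg]Br
Why: Weinreb ketone synthesis: the chelated tetrahedral intermediate stops at the methyl ketone (C10–C14) and protects C1 from enolisation, and the same reagent cleaves the acetate and frees the C6 hydroxyl.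

Step 12
Reactants: 14 (3S,5S,6Z)-5-(tert-butyldimethylsilyloxy)-6-[(tert-butyldiphenylsilyloxy)methyl]-8-hydroxy-3-(triethylsilyloxy)oct-6-en-2-one
Product: 15 (2Z,4S,6S)-4-(tert-butyldimethylsilyloxy)-3-[(tert-butyldiphenylsilyloxy)methyl]-7-oxo-6-(triethylsilyloxy)oct-2-enal
Conditions: MnO2, CH2Cl2, rt
Reagents that add atoms: none
Why: Chemoselective heterogeneous oxidation of the primary allylic alcohol; the neutral conditions should leave the Z geometry and the α-silyloxy ketone unchanged.

Step 13
Reactants: 16 (S)-4-benzyl-1,3-oxazolidin-2-one; 17 methyl 4-chloro-4-oxobutanoate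
Product: 18 methyl 4-[(4S)-4-benzyl-2-oxo-1,3-oxazolidin-3-yl]-4-oxobutanoate
Conditions: n-BuLi, THF, −78 °C; then 17, −78 → 0 °C
Reagents that add atoms: none
Why: N-Acylation of the lithiated oxazolidinone; the acid chloride reacts far faster than the methyl ester, which is kept for the later lactonisation.

Step 14
Reactants: 15 (2Z,4S,6S)-4-(tert-butyldimethylsilyloxy)-3-[(tert-butyldiphenylsilyloxy)methyl]-7-oxo-6-(triethylsilyloxy)oct-2-enal; 18 methyl 4-[(4S)-4-benzyl-2-oxo-1,3-oxazolidin-3-yl]-4-oxobutanoate
Product: 21 (4S)-4-benzyl-3-[(2R,3S)-5-oxo-2-R*-oxolane-3-carbonyl]-1,3-oxazolidin-2-one, via dibutylboron enolate 19 (not isolated), via syn-aldol hydroxy ester 20 (not isolated)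
Conditions: 18, Bu2BOTf, i-Pr2NEt, CH2Cl2, 0 °C; 15, −78 → 0 °C; pH 7 buffer, H2O2, MeOH; then pyridinium p-toluenesulfonate (cat.), toluene, 40 °C
Reagents that add atoms: none
Why: Evans syn-aldol: soft enolisation gives the Z-boron enolate 19 without touching methyl ester or methyl ketone, and the chair Zimmerman–Traxler transition state under control of the (S)-benzyl auxiliary sets C7 and C6 (C6–C7 bond). The C6 hydroxyl of 20 then closes on the methyl ester (5-exo-trig) and the syn relationship becomes the trans-disubstituted γ-lactone.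

Step 15
Reactants: 21 (4S)-4-benzyl-3-[(2R,3S)-5-oxo-2-R*-oxolane-3-carbonyl]-1,3-oxazolidin-2-one
Product: 22 (2R,3S)-5-oxo-2-R*-oxolane-3-carboxylic acid
Conditions: LiOH, H2O2, THF/H2O, 0 °C; Na2SO3; KHSO4 to pH 3
Reagents that add atoms: hydrogen peroxide, OO
Why: Hydroperoxide attacks the exocyclic imide carbonyl selectively and the peracid is reduced by sulfite. Its low basicity at 0 °C should avoid enolisation at C7 and C1, and any lactone that opens recloses on acidification.

Step 16
Reactants: 22 (2R,3S)-5-oxo-2-R*-oxolane-3-carboxylic acid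
Product: 24 (4S,5R)-4-(2-diazoacetyl)-5-R*-oxolan-2-one, via mixed carbonic anhydride 23 (not isolated)
Conditions: i-BuOCOCl, N-methylmorpholine, THF, −20 °C; then CH2N2 (excess), Et2O, −20 → 0 °C
Reagents that add atoms: diazomethane, C=[N+]=[N-]
Why: Acylation of diazomethane by a mixed anhydride (first stage of an Arndt–Eistert sequence) forms C8–C9 without generating HCl. The weak amine base and low temperature keep C7 from enolising, and the methyl ketone is inert to diazomethane in the absence of a Lewis acid.

Step 17
Reactants: 24 (4S,5R)-4-(2-diazoacetyl)-5-R*-oxolan-2-one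
Product: 25 (4S,5R)-4-(2-bromoacetyl)-5-R*-oxolan-2-one
Conditions: 48 % aq. HBr (1.05 equiv), Et2O, −30 °C, 10 min; NaHCO3
Reagents that add atoms: hydrogen bromide, Br
Why: C-Protonation of the diazoketone and displacement of N2 by bromide place bromine regiospecifically on C9; the single equivalent of acid is consumed within minutes at low temperature, which should spare the silyl ethers.

Step 18
Reactants: 25 (4S,5R)-4-(2-bromoacetyl)-5-R*-oxolan-2-one
Product: 27 (1S,3S,4Z,6R,7S,10R)-3-(tert-butyldimethylsilyloxy)-15-(tert-butyldiphenylsilyloxy)-10-hydroxy-8-oxo-1-(triethylsilyloxy)-13-norgermacr-4-en-6,12-olide, via diiodosamarium enolate 26 (not isolated)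
Conditions: SmI2 (2.5 equiv), THF, −78 °C, 25 added by syringe pump (final 0.003 M); aq. NH4Cl at −78 °C
Reagents that add atoms: none
Why: Two single-electron transfers from SmI2 cleave the C9–Br bond and give the trivalent samarium enolate 26 regiospecifically at C9, while the α-silyloxy ketone and the lactone are reduced far more slowly at −78 °C without a proton source or HMPA. The enolate adds to the C10 ketone through a metal-bridged cyclic transition state; the closest known reaction type is the SmI2-mediated intramolecular Reformatsky (reductive aldol) reaction used for medium and large rings. The ten-membered carbocycle closes in the 10-(enolendo)-exo-trig mode, C9 being the nucleophile and the exocyclic C10 oxygen becoming a samarium aldolate, which makes the addition effectively irreversible at low temperature. Ring closure should win over intermolecular addition because of the slow addition at high dilution and because the oxophilic metal holds enolate oxygen and ketone oxygen together, while the Z alkene and the trans-lactone remove rotors from the chain. C10 is the only new stereocentre (C9 is a methylene): the bulky, poorly coordinating triethylsilyloxy group on C1 stands anti to the incoming C9 (polar Felkin–Anh, C2 inside, H next to the C14 methyl), which gives the (10R)-carbinol. The step therefore needs regioselectivity (enolate at C9 and not at C7, secured by the position of bromine) and facial selectivity (Felkin–Anh rather than chelate, secured by the silyl ether and the absence of a stronger Lewis acid). Quenching at −78 °C avoids retro-aldol opening.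

Step 19
Reactants: 27 (1S,3S,4Z,6R,7S,10R)-3-(tert-butyldimethylsilyloxy)-15-(tert-butyldiphenylsilyloxy)-10-hydroxy-8-oxo-1-(triethylsilyloxy)-13-norgermacr-4-en-6,12-olide
Product: 28 (1S,3S,4Z,6R,7R,8R,10R)-3-(tert-butyldimethylsilyloxy)-15-(tert-butyldiphenylsilyloxy)-8,10-dihydroxy-1-(triethylsilyloxy)-13-norgermacr-4-en-6,12-olide
Conditions: Me4NBH(OAc)3, MeCN/AcOH (1:1), −30 → 0 °C
Reagents that add atoms: none
Why: Evans–Saksena reduction: the C10 hydroxyl exchanges onto boron and hydride is delivered intramolecularly through a six-membered transition state, which should give the 1,3-anti diol, that is (8R). The acidic medium suppresses retro-aldol cleavage and elimination at C7.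

Step 20
Reactants: 28 (1S,3S,4Z,6R,7R,8R,10R)-3-(tert-butyldimethylsilyloxy)-15-(tert-butyldiphenylsilyloxy)-8,10-dihydroxy-1-(triethylsilyloxy)-13-norgermacr-4-en-6,12-olide
Product: 29 (1S,3S,4Z,6R,7R,8R,10R,11RS)-3-(tert-butyldimethylsilyloxy)-15-(tert-butyldiphenylsilyloxy)-13-(dimethylamino)-8,10-dihydroxy-1-(triethylsilyloxy)germacr-4-en-6,12-olide
Conditions: LiN(i-Pr)2 (3.5 equiv), THF, −78 °C (28 added to the base); CH2=NMe2+ I− (4 equiv), −78 °C → rt
Reagents that add atoms: N,N-dimethylmethyleneiminium iodide (Eschenmoser's salt), C=[N+](C)C.[I-]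
Why: After reduction of C8 the lactone C11–H2 is the only enolisable position, and the dialkoxide enolate undergoes a Mannich reaction that brings in C13. It is done before acylation so that the stereocentre of the 2-methylbutanoate never meets an amide base; O-aminomethyl adducts of the alkoxides hydrolyse on work-up.

Step 21
Reactants: 29 (1S,3S,4Z,6R,7R,8R,10R,11RS)-3-(tert-butyldimethylsilyloxy)-15-(tert-butyldiphenylsilyloxy)-13-(dimethylamino)-8,10-dihydroxy-1-(triethylsilyloxy)germacr-4-en-6,12-olide
Product: 31 (1S,3S,4Z,6R,7R,8R,10R)-3-(tert-butyldimethylsilyloxy)-15-(tert-butyldiphenylsilyloxy)-8,10-dihydroxy-1-(triethylsilyloxy)germacra-4,11(13)-dien-6,12-olide, via trimethylammonium iodide 30 (not isolated)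
Conditions: MeI, MeOH/CH2Cl2, rt; evaporate; NaHCO3, CH2Cl2/H2O, rt
Reagents that add atoms: none
Why: N-Quaternisation followed by E1cB loss of trimethylamine gives the exocyclic methylene under very mild base and removes the C11 stereocentre.

Step 22
Reactants: 31 (1S,3S,4Z,6R,7R,8R,10R)-3-(tert-butyldimethylsilyloxy)-15-(tert-butyldiphenylsilyloxy)-8,10-dihydroxy-1-(triethylsilyloxy)germacra-4,11(13)-dien-6,12-olide; 32 (S)-2-methylbutanoic acid
Product: 33 (1S,3S,4Z,6R,7R,8R,10R)-3-(tert-butyldimethylsilyloxy)-15-(tert-butyldiphenylsilyloxy)-10-hydroxy-8-[(2S)-2-methylbutanoyloxy]-1-(triethylsilyloxy)germacra-4,11(13)-dien-6,12-olide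
Conditions: N,N′-dicyclohexylcarbodiimide, 4-(dimethylamino)pyridine (0.3 equiv), CH2Cl2, 0 °C → rt
Reagents that add atoms: none
Why: Steglich esterification: the secondary C8 hydroxyl is acylated while the tertiary C10 hydroxyl is not, and without strong base neither the α-stereocentre of the acid nor the methylene lactone should be affected.

Step 23
Reactants: 33 (1S,3S,4Z,6R,7R,8R,10R)-3-(tert-butyldimethylsilyloxy)-15-(tert-butyldiphenylsilyloxy)-10-hydroxy-8-[(2S)-2-methylbutanoyloxy]-1-(triethylsilyloxy)germacra-4,11(13)-dien-6,12-olide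
Product: 34 (1S,3S,4Z,6R,7R,8R,10R)-3-(tert-butyldimethylsilyloxy)-15-(tert-butyldiphenylsilyloxy)-1,10-dihydroxy-8-[(2S)-2-methylbutanoyloxy]germacra-4,11(13)-dien-6,12-olide
Conditions: pyridinium p-toluenesulfonate (0.2 equiv), MeOH/CH2Cl2, 0 °C
Reagents that add atoms: none
Why: Acid-catalysed methanolysis removes the triethylsilyl ether, which is cleaved far faster than the secondary TBS and the primary TBDPS ether.

Step 24
Reactants: 34 (1S,3S,4Z,6R,7R,8R,10R)-3-(tert-butyldimethylsilyloxy)-15-(tert-butyldiphenylsilyloxy)-1,10-dihydroxy-8-[(2S)-2-methylbutanoyloxy]germacra-4,11(13)-dien-6,12-olide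
Product: 35 (1S,3S,4Z,6R,7R,8R,10R)-3-(tert-butyldimethylsilyloxy)-15-(tert-butyldiphenylsilyloxy)-10-hydroxy-1-(methanesulfonyloxy)-8-[(2S)-2-methylbutanoyloxy]germacra-4,11(13)-dien-6,12-olide
Conditions: MsCl, Et3N, CH2Cl2, −20 °C
Reagents that add atoms: methanesulfonyl chloride, CS(=O)(=O)Cl
Why: Sulfene-mediated mesylation reaches the hindered secondary C1 hydroxyl and leaves the tertiary C10 hydroxyl free.

Step 25
Reactants: 35 (1S,3S,4Z,6R,7R,8R,10R)-3-(tert-butyldimethylsilyloxy)-15-(tert-butyldiphenylsilyloxy)-10-hydroxy-1-(methanesulfonyloxy)-8-[(2S)-2-methylbutanoyloxy]germacra-4,11(13)-dien-6,12-olide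
Product: 36 (1R,3S,4Z,6R,7R,8R,10R)-3-(tert-butyldimethylsilyloxy)-15-(tert-butyldiphenylsilyloxy)-1,10-epoxy-8-[(2S)-2-methylbutanoyloxy]germacra-4,11(13)-dien-6,12-olide
Conditions: DBU, MeCN, rt → 40 °C
Reagents that add atoms: none
Why: Intramolecular Williamson closure (3-exo-tet): the C10 oxygen attacks C1 anti to the mesylate, inverting C1 (S to R) with retention at C10, which gives the trans-epoxide. The amidine base is non-nucleophilic and tolerated by methylene lactone and ester.

Step 26
Reactants: 36 (1R,3S,4Z,6R,7R,8R,10R)-3-(tert-butyldimethylsilyloxy)-15-(tert-butyldiphenylsilyloxy)-1,10-epoxy-8-[(2S)-2-methylbutanoyloxy]germacra-4,11(13)-dien-6,12-olide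
Product: 37 (1R,3S,4Z,6R,7R,8R,10R)-1,10-epoxy-3,15-dihydroxy-8-[(2S)-2-methylbutanoyloxy]germacra-4,11(13)-dien-6,12-olide (CNP0267576.2)
Conditions: Bu4NF, AcOH (1:1), THF, 0 °C → rt
Reagents that add atoms: none
Why: Buffered fluoride cleaves both silyl ethers; the near-neutral medium should avoid epoxide opening, conjugate addition to the methylene lactone and acyl migration.

## Compound list

1 | (S)-3-hydroxyoxolan-2-one | O=C1OCC[C@@H]1O | starting material
2 | (S)-3-(triethylsilyloxy)oxolan-2-one | O=C1OCC[C@@H]1O[Si](CC)(CC)CC | intermediate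
3 | (S)-4-hydroxy-N-methoxy-N-methyl-2-(triethylsilyloxy)butanamide | CON(C)C(=O)[C@H](CCO)O[Si](CC)(CC)CC | intermediate
4 | (S)-N-methoxy-N-methyl-4-oxo-2-(triethylsilyloxy)butanamide | CON(C)C(=O)[C@H](CC=O)O[Si](CC)(CC)CC | intermediate
5 | but-2-yne-1,4-diol | OCC#CCO | starting material
6 | 4-(tert-butyldiphenylsilyloxy)but-2-yn-1-ol | OCC#CCO[Si](c1ccccc1)(c1ccccc1)C(C)(C)C | intermediate
7 | sodium alkenylalanate (cyclic ate complex from hydroalumination of 6) | [Na+].COCCO[Al-]1(OCCOC)OCC=C1CO[Si](c2ccccc2)(c2ccccc2)C(C)(C)C | intermediate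
8 | (Z)-4-(tert-butyldiphenylsilyloxy)-3-iodobut-2-en-1-ol | OC/C=C(\I)CO[Si](c1ccccc1)(c1ccccc1)C(C)(C)C | intermediate
9 | (Z)-4-(tert-butyldiphenylsilyloxy)-3-iodobut-2-en-1-yl acetate | CC(=O)OC/C=C(\I)CO[Si](c1ccccc1)(c1ccccc1)C(C)(C)C | intermediate
10 | (2S,4RS,5Z)-7-acetoxy-5-[(tert-butyldiphenylsilyloxy)methyl]-4-hydroxy-N-methoxy-N-methyl-2-(triethylsilyloxy)hept-5-enamide | CON(C)C(=O)[C@H](CC(O)/C(CO[Si](c1ccccc1)(c1ccccc1)C(C)(C)C)=C\COC(C)=O)O[Si](CC)(CC)CC | intermediate
11 | (2S,5Z)-7-acetoxy-5-[(tert-butyldiphenylsilyloxy)methyl]-N-methoxy-N-methyl-4-oxo-2-(triethylsilyloxy)hept-5-enamide | CON(C)C(=O)[C@H](CC(=O)/C(CO[Si](c1ccccc1)(c1ccccc1)C(C)(C)C)=C\COC(C)=O)O[Si](CC)(CC)CC | intermediate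
12 | (2S,4S,5Z)-7-acetoxy-5-[(tert-butyldiphenylsilyloxy)methyl]-4-hydroxy-N-methoxy-N-methyl-2-(triethylsilyloxy)hept-5-enamide | CON(C)C(=O)[C@H](C[C@H](O)/C(CO[Si](c1ccccc1)(c1ccccc1)C(C)(C)C)=C\COC(C)=O)O[Si](CC)(CC)CC | intermediate
13 | (2S,4S,5Z)-7-acetoxy-4-(tert-butyldimethylsilyloxy)-5-[(tert-butyldiphenylsilyloxy)methyl]-N-methoxy-N-methyl-2-(triethylsilyloxy)hept-5-enamide | CON(C)C(=O)[C@H](C[C@H](O[Si](C)(C)C(C)(C)C)/C(CO[Si](c1ccccc1)(c1ccccc1)C(C)(C)C)=C\COC(C)=O)O[Si](CC)(CC)CC | intermediate
14 | (3S,5S,6Z)-5-(tert-butyldimethylsilyloxy)-6-[(tert-butyldiphenylsilyloxy)methyl]-8-hydroxy-3-(triethylsilyloxy)oct-6-en-2-one | CC(=O)[C@@H](O[Si](CC)(CC)CC)C[C@H](O[Si](C)(C)C(C)(C)C)/C(CO[Si](c1ccccc1)(c1ccccc1)C(C)(C)C)=C\CO | intermediate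
15 | (2Z,4S,6S)-4-(tert-butyldimethylsilyloxy)-3-[(tert-butyldiphenylsilyloxy)methyl]-7-oxo-6-(triethylsilyloxy)oct-2-enal | CC(=O)[C@@H](O[Si](CC)(CC)CC)C[C@H](O[Si](C)(C)C(C)(C)C)/C(CO[Si](c1ccccc1)(c1ccccc1)C(C)(C)C)=C\C=O | intermediate
16 | (S)-4-benzyl-1,3-oxazolidin-2-one | O=C1N[C@@H](Cc2ccccc2)CO1 | starting material
17 | methyl 4-chloro-4-oxobutanoate | COC(=O)CCC(=O)Cl | starting material
18 | methyl 4-[(4S)-4-benzyl-2-oxo-1,3-oxazolidin-3-yl]-4-oxobutanoate | COC(=O)CCC(=O)N1C(=O)OC[C@@H]1Cc1ccccc1 | intermediate
19 | dibutylboron (Z)-enolate of 18 | CCCCB(CCCC)O/C(=C\CC(=O)OC)N1C(=O)OC[C@@H]1Cc1ccccc1 | intermediate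
20 | methyl (3S,4R)-3-[(4S)-4-benzyl-2-oxo-1,3-oxazolidine-3-carbonyl]-4-hydroxy-4-R*-butanoate (syn-aldol) | CC(=O)[C@@H](O[Si](CC)(CC)CC)C[C@H](O[Si](C)(C)C(C)(C)C)/C(CO[Si](c1ccccc1)(c1ccccc1)C(C)(C)C)=C\[C@@H](O)[C@H](CC(=O)OC)C(=O)N2C(=O)OC[C@@H]2Cc3ccccc3 | intermediate
21 | (4S)-4-benzyl-3-[(2R,3S)-5-oxo-2-R*-oxolane-3-carbonyl]-1,3-oxazolidin-2-one | CC(=O)[C@@H](O[Si](CC)(CC)CC)C[C@H](O[Si](C)(C)C(C)(C)C)/C(CO[Si](c1ccccc1)(c1ccccc1)C(C)(C)C)=C\[C@H]2OC(=O)C[C@@H]2C(=O)N3C(=O)OC[C@@H]3Cc4ccccc4 | intermediate
22 | (2R,3S)-5-oxo-2-R*-oxolane-3-carboxylic acid | CC(=O)[C@@H](O[Si](CC)(CC)CC)C[C@H](O[Si](C)(C)C(C)(C)C)/C(CO[Si](c1ccccc1)(c1ccccc1)C(C)(C)C)=C\[C@H]2OC(=O)C[C@@H]2C(=O)O | intermediate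
23 | mixed isobutyl carbonic anhydride of 22 | CC(=O)[C@@H](O[Si](CC)(CC)CC)C[C@H](O[Si](C)(C)C(C)(C)C)/C(CO[Si](c1ccccc1)(c1ccccc1)C(C)(C)C)=C\[C@H]2OC(=O)C[C@@H]2C(=O)OC(=O)OCC(C)C | intermediate
24 | (4S,5R)-4-(2-diazoacetyl)-5-R*-oxolan-2-one | CC(=O)[C@@H](O[Si](CC)(CC)CC)C[C@H](O[Si](C)(C)C(C)(C)C)/C(CO[Si](c1ccccc1)(c1ccccc1)C(C)(C)C)=C\[C@H]2OC(=O)C[C@@H]2C(=O)C=[N+]=[N-] | intermediate
25 | (4S,5R)-4-(2-bromoacetyl)-5-R*-oxolan-2-one (seco bromomethyl ketone) | CC(=O)[C@@H](O[Si](CC)(CC)CC)C[C@H](O[Si](C)(C)C(C)(C)C)/C(CO[Si](c1ccccc1)(c1ccccc1)C(C)(C)C)=C\[C@H]2OC(=O)C[C@@H]2C(=O)CBr | intermediate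
26 | diiodosamarium C9-enolate of the C8 ketone | CC(=O)[C@@H](O[Si](CC)(CC)CC)C[C@H](O[Si](C)(C)C(C)(C)C)/C(CO[Si](c1ccccc1)(c1ccccc1)C(C)(C)C)=C\[C@H]2OC(=O)C[C@@H]2C(=C)O[Sm](I)I | intermediate
27 | (1S,3S,4Z,6R,7S,10R)-3-(tert-butyldimethylsilyloxy)-15-(tert-butyldiphenylsilyloxy)-10-hydroxy-8-oxo-1-(triethylsilyloxy)-13-norgermacr-4-en-6,12-olide | O=C1O[C@@H]2/C=C(/CO[Si](c3ccccc3)(c3ccccc3)C(C)(C)C)[C@@H](O[Si](C)(C)C(C)(C)C)C[C@H](O[Si](CC)(CC)CC)[C@](C)(O)CC(=O)[C@H]2C1 | intermediate
28 | (1S,3S,4Z,6R,7R,8R,10R)-3-(tert-butyldimethylsilyloxy)-15-(tert-butyldiphenylsilyloxy)-8,10-dihydroxy-1-(triethylsilyloxy)-13-norgermacr-4-en-6,12-olide | O=C1O[C@@H]2/C=C(/CO[Si](c3ccccc3)(c3ccccc3)C(C)(C)C)[C@@H](O[Si](C)(C)C(C)(C)C)C[C@H](O[Si](CC)(CC)CC)[C@](C)(O)C[C@@H](O)[C@H]2C1 | intermediate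
29 | 13-(dimethylamino) Mannich base of 28 (C11 epimers) | CN(C)CC1C(=O)O[C@@H]2/C=C(/CO[Si](c3ccccc3)(c3ccccc3)C(C)(C)C)[C@@H](O[Si](C)(C)C(C)(C)C)C[C@H](O[Si](CC)(CC)CC)[C@](C)(O)C[C@@H](O)[C@@H]12 | intermediate
30 | 13-(trimethylammonio) iodide of 29 | C[N+](C)(C)CC1C(=O)O[C@@H]2/C=C(/CO[Si](c3ccccc3)(c3ccccc3)C(C)(C)C)[C@@H](O[Si](C)(C)C(C)(C)C)C[C@H](O[Si](CC)(CC)CC)[C@](C)(O)C[C@@H](O)[C@@H]12.[I-] | intermediate
31 | (1S,3S,4Z,6R,7R,8R,10R)-3-(tert-butyldimethylsilyloxy)-15-(tert-butyldiphenylsilyloxy)-8,10-dihydroxy-1-(triethylsilyloxy)germacra-4,11(13)-dien-6,12-olide | C=C1C(=O)O[C@@H]2/C=C(/CO[Si](c3ccccc3)(c3ccccc3)C(C)(C)C)[C@@H](O[Si](C)(C)C(C)(C)C)C[C@H](O[Si](CC)(CC)CC)[C@](C)(O)C[C@@H](O)[C@@H]12 | intermediate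
32 | (S)-2-methylbutanoic acid | CC[C@H](C)C(=O)O | starting material
33 | 8-O-[(2S)-2-methylbutanoyl] ester of 31 | C=C1C(=O)O[C@@H]2/C=C(/CO[Si](c3ccccc3)(c3ccccc3)C(C)(C)C)[C@@H](O[Si](C)(C)C(C)(C)C)C[C@H](O[Si](CC)(CC)CC)[C@](C)(O)C[C@@H](OC(=O)[C@@H](C)CC)[C@@H]12 | intermediate
34 | (1S,10R)-1,10-diol from 33 | C=C1C(=O)O[C@@H]2/C=C(/CO[Si](c3ccccc3)(c3ccccc3)C(C)(C)C)[C@@H](O[Si](C)(C)C(C)(C)C)C[C@H](O)[C@](C)(O)C[C@@H](OC(=O)[C@@H](C)CC)[C@@H]12 | intermediate
35 | (1S)-1-O-methanesulfonate of 34 | C=C1C(=O)O[C@@H]2/C=C(/CO[Si](c3ccccc3)(c3ccccc3)C(C)(C)C)[C@@H](O[Si](C)(C)C(C)(C)C)C[C@H](OS(C)(=O)=O)[C@](C)(O)C[C@@H](OC(=O)[C@@H](C)CC)[C@@H]12 | intermediate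
36 | (1R,3S,4Z,6R,7R,8R,10R)-3-(tert-butyldimethylsilyloxy)-15-(tert-butyldiphenylsilyloxy)-1,10-epoxy-8-[(2S)-2-methylbutanoyloxy]germacra-4,11(13)-dien-6,12-olide | C=C1C(=O)O[C@@H]2/C=C(/CO[Si](c3ccccc3)(c3ccccc3)C(C)(C)C)[C@@H](O[Si](C)(C)C(C)(C)C)C[C@H]4O[C@]4(C)C[C@@H](OC(=O)[C@@H](C)CC)[C@@H]12 | intermediate
37 | (1R,3S,4Z,6R,7R,8R,10R)-1,10-epoxy-3,15-dihydroxy-8-[(2S)-2-methylbutanoyloxy]germacra-4,11(13)-dien-6,12-olide | C=C1C(=O)O[C@@H]2/C=C(/CO)[C@@H](O)C[C@H]3O[C@]3(C)C[C@@H](OC(=O)[C@@H](C)CC)[C@@H]12 | target

## Step count and risks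

Total step count: 26. Longest linear sequence: 22 steps (1 → 37 through steps 1–3, 7–12 and 14–26; the branch from 5 through steps 4–6 is equally long). Step 13 is a one-step side branch.

Least certain steps:

Step 18 (key step). The most likely failure is that the samarium enolate forms but does not close the ring at −78 °C, because of the entropic and transannular cost of a ten-membered ring. Protonation on work-up (simple debromination), intermolecular addition, or, on warming, proton transfer to C7 with expulsion of the lactone carboxylate would then take over. A second risk is poor facial selectivity at C10 if samarium bridges the C10 carbonyl and the C1 oxygen. Fallback: an open-transition-state Mukaiyama aldol in place of the metal-bridged reductive aldol. It sets out from 25, which is converted by reductive silylation (Zn, Me3SiCl, Et2O) into the regiospecific C9 trimethylsilyl enol ether F1. F1 is then treated at high dilution with BF3·OEt2 in CH2Cl2 at −78 °C; this Lewis acid cannot chelate, so Felkin–Anh control should hold, and after loss of the silyl group the route is rejoined at 27.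

Step 17. The C1 triethylsilyl ether may be lost (followed by C1 epimerisation of the free α-hydroxy ketone) if the acid is not consumed fast enough. Fallback: avoid free aqueous acid by a Nierenstein reaction. Starting from acid 22, 1-chloro-N,N,2-trimethylprop-1-en-1-amine gives the acid chloride F2 under neutral conditions. Slow addition of one equivalent of diazomethane without base lets the HCl released on diazoketone formation be consumed at once by that diazoketone (24, formed in passing), giving the chloromethyl ketone F3. Finkelstein exchange (LiBr, acetone) returns to 25.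

Step 19. In the ten-membered ring the chair-like intramolecular hydride delivery may be overridden by the ring conformation, so that the facial selectivity is poor or inverted. Fallback: external hydride delivery followed by inversion. Starting from 27, Et2BOMe/NaBH4 (THF/MeOH, −78 °C) reduces the boron chelate from outside and should give the 8-epimeric syn-diol F4. Mitsunobu reaction of F4 with chloroacetic acid inverts C8 to the chloroacetate F5, and thiourea/NaHCO3 removes the chloroacetyl group without an alkoxide base, rejoining the route at 28.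

Step 20. Before the lactone is enolised, the C8 alkoxide may attack C12 and move the lactone to the 8,12-position, or the triethylsilyl group may migrate from O1 to the C10 alkoxide. Fallback: remove both alkoxides from the picture. Starting from 28, both hydroxyls are capped with 1-(trimethylsilyl)imidazole to give the bis-trimethylsilyl ether F6. F6 is methylenated with only a slight excess of base through Mannich base F7 and ammonium salt F8 to the methylene lactone F9, and the two trimethylsilyl ethers are removed with citric acid in methanol at 0 °C, which rejoins the route at 31.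

Step 26. During the long exposure that the TBDPS ether needs, the epoxide may open (transannular attack by C4=C5 or by the liberated hydroxyls) or the methylene lactone may take up a nucleophile. Fallback: change the order so that the epoxide never meets the desilylation. Starting from mesylate 35, both silyl ethers are removed with HF·pyridine buffered with pyridine (THF, 0 °C → rt), giving the mesylate triol F10. DBU in MeCN then closes the epoxide as the last step and delivers 37 directly.

## Further compounds

F1 | step 18 | C9 trimethylsilyl enol ether of the C8 ketone: (4S,5R)-4-[1-(trimethylsilyloxy)ethenyl]-5-R*-oxolan-2-one | CC(=O)[C@@H](O[Si](CC)(CC)CC)C[C@H](O[Si](C)(C)C(C)(C)C)/C(CO[Si](c1ccccc1)(c1ccccc1)C(C)(C)C)=C\[C@H]2OC(=O)C[C@@H]2C(=C)O[Si](C)(C)C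
F2 | step 17 | (2R,3S)-5-oxo-2-R*-oxolane-3-carbonyl chloride | CC(=O)[C@@H](O[Si](CC)(CC)CC)C[C@H](O[Si](C)(C)C(C)(C)C)/C(CO[Si](c1ccccc1)(c1ccccc1)C(C)(C)C)=C\[C@H]2OC(=O)C[C@@H]2C(Cl)=O
F3 | step 17 | (4S,5R)-4-(2-chloroacetyl)-5-R*-oxolan-2-one | CC(=O)[C@@H](O[Si](CC)(CC)CC)C[C@H](O[Si](C)(C)C(C)(C)C)/C(CO[Si](c1ccccc1)(c1ccccc1)C(C)(C)C)=C\[C@H]2OC(=O)C[C@@H]2C(=O)CCl
F4 | step 19 | (8S)-epimer of diol 28 (syn-8,10-diol) | O=C1O[C@@H]2/C=C(/CO[Si](c3ccccc3)(c3ccccc3)C(C)(C)C)[C@@H](O[Si](C)(C)C(C)(C)C)C[C@H](O[Si](CC)(CC)CC)[C@](C)(O)C[C@H](O)[C@H]2C1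
F5 | step 19 | (8R)-8-O-chloroacetate of 28 | O=C1O[C@@H]2/C=C(/CO[Si](c3ccccc3)(c3ccccc3)C(C)(C)C)[C@@H](O[Si](C)(C)C(C)(C)C)C[C@H](O[Si](CC)(CC)CC)[C@](C)(O)C[C@@H](OC(=O)CCl)[C@H]2C1
F6 | step 20 | 8,10-bis(trimethylsilyl) ether of 28 | O=C1O[C@@H]2/C=C(/CO[Si](c3ccccc3)(c3ccccc3)C(C)(C)C)[C@@H](O[Si](C)(C)C(C)(C)C)C[C@H](O[Si](CC)(CC)CC)[C@](C)(O[Si](C)(C)C)C[C@@H](O[Si](C)(C)C)[C@H]2C1
F7 | step 20 | 13-(dimethylamino) Mannich base of F6 (C11 epimers) | CN(C)CC1C(=O)O[C@@H]2/C=C(/CO[Si](c3ccccc3)(c3ccccc3)C(C)(C)C)[C@@H](O[Si](C)(C)C(C)(C)C)C[C@H](O[Si](CC)(CC)CC)[C@](C)(O[Si](C)(C)C)C[C@@H](O[Si](C)(C)C)[C@@H]12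
F8 | step 20 | 13-(trimethylammonio) iodide of F7 | C[N+](C)(C)CC1C(=O)O[C@@H]2/C=C(/CO[Si](c3ccccc3)(c3ccccc3)C(C)(C)C)[C@@H](O[Si](C)(C)C(C)(C)C)C[C@H](O[Si](CC)(CC)CC)[C@](C)(O[Si](C)(C)C)C[C@@H](O[Si](C)(C)C)[C@@H]12.[I-]
F9 | step 20 | 8,10-bis(trimethylsilyl) ether of 31 | C=C1C(=O)O[C@@H]2/C=C(/CO[Si](c3ccccc3)(c3ccccc3)C(C)(C)C)[C@@H](O[Si](C)(C)C(C)(C)C)C[C@H](O[Si](CC)(CC)CC)[C@](C)(O[Si](C)(C)C)C[C@@H](O[Si](C)(C)C)[C@@H]12
F10 | step 26 | (1S,3S,4Z,6R,7R,8R,10R)-3,10,15-trihydroxy-1-(methanesulfonyloxy)-8-[(2S)-2-methylbutanoyloxy]germacra-4,11(13)-dien-6,12-olide | C=C1C(=O)O[C@@H]2/C=C(/CO)[C@@H](O)C[C@H](OS(C)(=O)=O)[C@](C)(O)C[C@@H](OC(=O)[C@@H](C)CC)[C@@H]12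
A1 | alternative 1 | 3,15-bis(tert-butyldimethylsilyl) ether of 37 | C=C1C(=O)O[C@@H]2/C=C(/CO[Si](C)(C)C(C)(C)C)[C@@H](O[Si](C)(C)C(C)(C)C)C[C@H]3O[C@]3(C)C[C@@H](OC(=O)[C@@H](C)CC)[C@@H]12
A2 | alternative 1 | ring acid: 3,15-bis(tert-butyldimethylsilyloxy)-1,10-epoxy-8-[(2S)-2-methylbutanoyloxy]germacra-4,11(13)-dien-12-oic acid (C6 methylene) | C=C(C(=O)O)[C@H]1C/C=C(/CO[Si](C)(C)C(C)(C)C)[C@@H](O[Si](C)(C)C(C)(C)C)C[C@H]2O[C@]2(C)C[C@H]1OC(=O)[C@@H](C)CC
A3 | alternative 2 | isoxazoline-bridged ten-membered lactone (C1=N, O on C3; 10-O-triethylsilyl, 8-O-4-methoxybenzyl, 15-O-tert-butyldimethylsilyl) | O=C1O[C@@H]2/C=C(/CO[Si](C)(C)C(C)(C)C)[C@@H]3CC(=NO3)[C@](C)(O[Si](CC)(CC)CC)C[C@@H](OCc4ccc(OC)cc4)[C@H]2C1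
A4 | alternative 2 | seco C1 aldoxime with terminal C2=C3 vinyl group on the trans-lactone | ON=C[C@](C)(O[Si](CC)(CC)CC)C[C@@H](OCc1ccc(OC)cc1)[C@H]2CC(=O)O[C@@H]2/C=C(/CO[Si](C)(C)C(C)(C)C)C=C
A5 | alternative 3 | cyclodeca-4,10(1)-dien-6-one with 3-O-tert-butyldimethylsilyl and 8-O-4-methoxybenzyl ethers | O=C1/C=C(/C)[C@@H](O[Si](C)(C)C(C)(C)C)C/C=C(\C)C[C@@H](OCc2ccc(OC)cc2)C1
A6 | alternative 3 | 4-(tert-butyldimethylsilyloxy)-1-[(E)-2-(4-methoxybenzyloxy)ethenyl]-3-methyl-6-(prop-1-en-2-yl)cyclohex-2-en-1-ol (alkenyl groups trans) | O[C@]1(/C=C/OCc2ccc(OC)cc2)C=C(C)[C@@H](O[Si](C)(C)C(C)(C)C)C[C@@H]1C(C)=C
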